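**The race.** The constants of this flask describe a race for the partner: it couples with dissolved substrate to target, or it decays alone.

solid substrate 0.33 M; partner 0.264 M (fed, over 12 s); time 2.0 h

- which holds at 2.0 h: what has brought the reaction to rest, or that it has not come to rest (for what has run out or reacted, a solid counts together with what of it has only dissolved) (all of the solid substrate has reacted / forward and back rates have come level / the partner has run out first / it is still moving)
- part of the solid substrate that has turned into other species by 2.0 h (what has only dissolved does not count)
- side product at 2.0 h, in percent of the solid substrate charged

- a species is counted by the solid substrate in it: one side product counts as two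
- amounts and yields of target count crystals too
- given per volume of solution although it is solid: solid substrate, crystals
- at the start none of the solid substrate is in solution
- what has only dissolved of solid substrate counts as not reacted
- the reaction counts as stopped when no species that holds the solid substrate changes by six tenths of a point or more over the second half of the time
- run time (flask): 2.0 h

    solid substrate ⇌ dissolved substrate, rate k1*(cs1 - [dissolved substrate]) while solid is left; crystals form when [dissolved substrate] > cs1 (cs1 = 0.23 M, k1 = 0.93 s⁻¹)
    dissolved substrate + partner → target (k2 = 0.048 M⁻¹ s⁻¹)
    solid substrate + target → side product (k3 = 0.059 M⁻¹ s⁻¹)
    crystals ⇌ target, rate k4*(cs4 - [target]) while solid is left; crystals form when [target] > cs4 (cs4 = 39 mM, k4 = 0.13 s⁻¹)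
    partner → decomposed reagent (k5 = 0.088 s⁻¹)

**In the flask.** Solid substrate dissolves on a time scale of 1.08 s, shorter than the feed of 12 s. So c(dissolved substrate) stands near 0.23 M while solid is left. Coupling is then pseudo-first-order in partner, with coefficient 0.0110 s⁻¹, against 0.088 s⁻¹ for decay. Both rates carry c(partner), so with c(dissolved substrate) at saturation their division drops time out. It gives 11.1%, the capture share: coupling rate over the sum of coupling and decay rates.

**On return.** This flask should make 29.4 mM of target, below its solubility of 39 mM, so no crystals should form. Target then takes up solid substrate and becomes side product, which holds two substrate units. That draws at most 58.8 mM of solid, less than the 0.100 M beyond saturation. Solid should remain, and the partner should be the limiting reagent, with a decay half-life of 0.13 min. The reckoning gives conversion 17.8% and side product 17.8%.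

**Leave alone.** The capture share tells how much target forms, not how soon it passes on. By the step to side product alone, with solid substrate as charged, dissolved target has a half-life of 0.59 min. So this flask stays stirred and the run is not cut short.

**Forecast.** It says the partner has run out first, with conversion 17.7% and side product 17.7%, on the ground that “the partner decomposes about eight times faster than it couples”.

**Simulation.** This flask gives the partner has run out first, with conversion 17.6% and side product 17.6%. At 2.00 h it holds solid substrate 12.7%, dissolved substrate 69.7% and partner 0%.

**Reason, neighbour.** Decay of the partner is the main reason for the low conversion in this flask: without that step the run reaches 81.1% instead of 17.6%. The neighbour with 0.66 M of partner has a capture yield of 73.6 mM of target. That could draw 147 mM of solid, more than the excess, so the reckoning stops at 30.3%. The neighbour's computed conversion is 30.3%, with solid substrate at 0% and side product at 16.8%.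

The numbers belong to no real substance; the rest is arithmetic.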